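You asked how long the chains are at 1.0 h and how much free monomer has reacted by then, and your hunch was that chain length follows the charge. That hunch is where we start.

- violet: free monomer 2.1 M; initiator 150 mM; run made earlier
- flask: free monomer 2.1 M; initiator 74 mM; time 1.0 h

violet run (percent of the free monomer charged)

| time / min | monomer in chains / % | free monomer / % |
|---|---|---|
| 0.667 | 10 | 91 |
| 2.00 | 31 | 67 |
| 3.00 | 45 | 55 |
| 5.00 | 63 | 40 |
| 8.00 | 75 | 23 |
| 10.0 | 80 | 21 |
| 12.0 | 86 | 12 |

(each reading ± 1.5 percentage points)

- average number of monomer units in a chain (chains begun, living or dead) at 1.0 h
- part of the free monomer that has reacted at 1.0 h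

- the average divides the monomer in chains by the number of chains begun, living and dead together
- the earlier runs do not show the number of chains; that part of a forecast is a guess
- no earlier run changes the charge of initiator; that part of a forecast is a guess

In the violet run, free monomer stands at 12% by 12.0 min. The flask has half the initiator but runs 5.00 times as long, so we expect it to be well advanced. The readings show no chain count, so we freeze that count at the initiator charge. This gives the charge ratio, free monomer charged per initiator charged, 28.4. Multiplied by the part reacted, it gives the average chain if each initiator begins one chain, and the chain is longer if some initiators begin none. We commit to about 28.4 as a floor.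

The forecast gives 31 (25 to 70) and 97% (88% to 99.8%). Its chain length lies above our 28.4, and its range leans high: “Incomplete initiator efficiency would raise this”.

The flask gives 62.1 and 93.1%.

    living end + free monomer → dead end A (k = 0.00200 M⁻¹ s⁻¹)
    2 initiator → spent initiator B (k = 0.240 M⁻¹ s⁻¹)
    free monomer + initiator → living end + monomer in chains (k = 0.00490 M⁻¹ s⁻¹)
    free monomer + living end → monomer in chains + living end, rate k4*[living end]*[free monomer] (k = 0.130 M⁻¹ s⁻¹)

In the flask, the floor at 93.1% is 26.4, so 42.6% of the initiator began a chain; this share is the initiator efficiency. By 0.100 h, initiator in the flask was down to 1.53% of its charge and spent initiator B already stood at 0.0214 M, which at two initiators each is 58.0% of that charge. Growth on living ends then took free monomer in the flask from 46.5% to 6.92% by 1.00 h.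

In a neighbour flask with 0.018 M of initiator, the charge ratio is 117, and at its 41.4% reacted the floor is 48.3. The simulation gives 66.0 for that neighbour, a share of 73.2%.

The readings were generated by integration for an exercise, noise included.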